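## Structural features

The target is an isoflavone: benzene ring A is fused to pyranone ring C across C4a–C8a, and ring B, a 4-hydroxy-3,5-dimethoxyphenyl group, is attached to C3 by a single bond. Ring A is fully differentiated, with methoxy on C5 (peri to the C4 carbonyl), methyl on C6, a free hydroxyl on C7 and hydrogen on C8. There is no stereocenter, so no stereocenters stand next to each other and none has to be set or preserved. The fragile points are the two free phenols, the 5-methoxy group (cleaved preferentially by chelating Lewis acids such as BCl3 or AlCl3) and the C2=C3 bond of the vinylogous ester (open to nucleophiles at C2 and to over-hydrogenation). The real difficulty is regiochemical: the contiguous substituents on C4a, C5, C6 and C7 must be placed without ambiguity, and O5 (methyl ether) must end up different from O7 (free hydroxyl) although both flank the C6 methyl group. The key step exploits the fact that O1 (on C8a) and the C4 carbonyl carbon (on C4a) sit on adjacent carbons of ring A with the O5 substituent next to C4a. That is the pattern left when an oxygen nucleophile adds to the distal carbon of a 3-alkoxyaryne and the aryl anion formed ortho to the alkoxy group is acylated.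

## Logic of the disconnections

20 to 19: the two O–CH2Ph bonds on O7 and O4' are cut. Free phenols would add to the aryne, so both oxygens must be masked, and benzyl is chosen because one hydrogenolysis releases both while the three methyl ethers stay. The gain is a one-step end game in which the 5-methoxy group never has to be installed late. The demand on the forward step is that hydrogenolysis stops before the C2=C3 bond is reduced.

19 to 12 and 17 (through 18): the bonds O1–C8a and C4–C4a are cut, which opens ring C. An aryne offers exactly two adjacent reactive carbons, and the oxido-acrylate offers a nucleophilic oxygen and an electrophilic ester carbon four atoms apart, so the two fragments close a six-membered ring. The gain is full convergence: ring B, C2, C3 and every oxygen substituent are already in place. The forward step must add oxygen (not carbon) at C8a (not C4a), and the aryl anion must reach the ester before it is protonated.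

12 to 10 (through 11), 10 to 6 (through 7, 8, 9) and 6 to 5: the O–S bond of the triflate, the C8a–Si bond and the carbamoyl C–O bond are cut. Two design decisions are made here.
- O5 is carried as the target's own methyl ether and O7 as a benzyl ether. Two identical acetals would force four operations after the annulation (acetal removal, selective O7 protection, O5 methylation, deprotection).
- Silicon is placed on C8a and the triflate oxygen on C4a. This isomer gives the same aryne 18 as the one with triflate on C8a, and the carbon skeleton and the bonds formed are unchanged. It is preferred because the phenol oxygen of 5 has only one free ortho position (the other carries the methoxy group), so metalation directed by that oxygen can only reach C8a. A phenol on C8a would have two ortho positions, flanked by OMe and OBn, that cannot be told apart reliably.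

The gain is a regiospecific, metal-catalyst-free route to an unsymmetrical aryne precursor. The forward steps must lithiate faster than the carbamoyl group migrates or the benzylic positions are deprotonated, and must triflate a hindered phenoxide.

5 to 3 (through 4), 3 to 2 and 2 to 1: the C4a–O bond (retro-Dakin, back to C4a–CHO), the O5–CH3 bond and the O7–CH2Ph bond are cut. In 1 the formyl group hydrogen-bonds one hydroxyl and leaves the other free, which provides the O5/O7 differentiation for nothing. The formyl carbon is then excised oxidatively to leave the phenol oxygen on C4a. The gain is a simple trisubstituted benzaldehyde as starting material. The forward steps must monoalkylate selectively and must migrate aryl, not hydride, in the peracid oxidation.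

17 to 15 and 16, 15 to 14 and 14 to 13: the C2–C3 bond (formyl carbon to the benzylic carbon), the benzyl ether O–C bond and the ester O–CH3 bond are cut. C2 comes from 16 in a crossed ester condensation in which only 15 can enolise. The methyl ester matches the formate, so alkoxide exchange cannot scramble the ester that later serves as the leaving group. The gain is a three-step branch from a commercial arylacetic acid. The forward step must formylate once and deliver the oxido-acrylate free of water.

## Other disconnections considered

Alternative 1: The cut is C4–C4a and C3–C4, with C4 supplied as carbon monoxide. In the forward step the aryl iodide A1 adds oxidatively to Pd(PPh3)4 (zerovalent palladium), CO inserts, the acylpalladium is transmetalated by the vinylboronate A2, and reductive elimination gives the aryl vinyl ketone A3.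
- In its favour: carbonylative cross-coupling is an established reaction class, so on precedent this alternative is better than the chosen key step. O5 (methyl) and O7 (silyl) are already different in A1, which makes it the equal of the chosen plan on that point. It is also modular.
- Against it here: A1 is electron-rich and substituted on both sides of the iodide, so oxidative addition and acyl transfer should be slow and direct coupling without CO can compete. A2 is prone to protodeboronation. A3 is a polymerisable Michael acceptor.
- The step closes no ring. Ring C still requires acetal removal, conjugate addition of the phenol and dehydrogenation, followed by desilylation and debenzylation.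
- Making A1 also needs a site-selective iodination of a pentasubstituted arene.
- Comparison: structurally it forms two C–C bonds but no ring, against one C–O bond, one C–C bond and ring C in the chosen step. Mechanistically it is the safer step. In step economy it is clearly worse, with four to five operations after the key step against one, plus the handling of CO.

Alternative 2: The cut dismantles ring A at C8–C8a, C5–C6, C7–C8 and C4a–C5. In the forward step irradiation of the diazoketone A4 causes Wolff rearrangement to a pyranonylketene. This adds the siloxyalkyne A5 in a [2+2] sense, the cyclobutenone opens (4π), closes onto the pyranone double bond (6π) and tautomerises to the chromone A6.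
- In its favour: four bonds and a whole benzene ring are made in one operation, which is better than the chosen step on bond count. The polarity of the ketene and ynol ether fixes the substitution pattern, and O5 emerges as a free chelated hydroxyl while O7 is a silyl ether, so the two oxygens are differentiated as well as in the chosen plan. The benzannulation is a known reaction type for aryl and heteroaryl diazoketones, so it is also better on precedent.
- Against it here: A4 has to be built from a 5-aryl-4-oxopyran-2-carboxylic acid, which is a multistep synthesis ending in a hazardous diazo transfer or diazomethane acylation.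
- 4-Pyranones are photolabile in their own right, and the double bond that must take part in the 6π closure belongs to a cross-conjugated vinylogous ester, so ketene dimerisation and pyranone photochemistry may compete.
- After the key step the chelated 5-hydroxyl must be methylated under forcing conditions and two different protecting groups removed.
- Comparison: structurally it is more ambitious (ring A instead of ring C) and mechanistically better precedented. It is less convergent, because ring B must be carried through the whole pyranone synthesis, and overall longer, with three steps after the key step against one.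

Alternative 3: The cut is C4–C4a only; O1–C8a is already present in the aryl vinyl ether A7. In the forward step (CF3CO)2O turns the acid A7 into a mixed anhydride, which acylates the ring A carbon ortho to the ether oxygen and closes ring C to give A8.
- In its favour: this is a classical, metal-free Friedel–Crafts closure, better than the chosen step on precedent. The symmetric ring A makes the site of acylation unambiguous, so on regiocontrol it is the equal of the chosen plan.
- Against it here: the symmetry is also the weakness. O5 and O7 carry the same isopropyl group and must be told apart after ring closure. The easy chelation-assisted dealkylation with BCl3 removes the group on O5, the opposite of what the target needs.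
- The end game therefore becomes full dealkylation (which also takes the ring B benzyl ether), selective protection of O7 and O4', methylation of O5 and deprotection.
- A7 requires O-vinylation of a phenol with the aryloxy group cis to the carboxyl, and its enol ether is acid-sensitive under the cyclisation conditions.
- Comparison: it forms one bond and one ring, against two bonds and one ring, and is equally convergent. Mechanistically it is the more secure step. It is three to four steps longer after ring closure.

Key step: step 10

Assumptions (remarks on the chemistry):
- 1 is taken to be purchasable; if it is not, Vilsmeier formylation of 2-methylresorcinol (POCl3, DMF) provides it in one step.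
- 17 is a mixture of enol and aldehyde tautomers. It is drawn and named as the chelated Z enol, and its double-bond geometry need not be controlled because the enolate equilibrates in step 10.
- The constitution and numbering of both coupling partners and of the annulation product were re-derived from the target. The regiochemical sense (O1 on C8a, C4 on C4a, O5 next to C4a) and the Z descriptor of 17 are consistent, so no connectivity needs correcting. The changes are in design only: O5 as methyl and O7 as benzyl in 12, and silicon and triflate exchanged between C8a and C4a, giving the same aryne 18.

## Route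

Step 1
Reactants: 1 2,4-dihydroxy-3-methylbenzaldehyde
Product: 2 4-(benzyloxy)-2-hydroxy-3-methylbenzaldehyde
Conditions: BnBr (1.05 equiv), NaHCO3, KI (cat.), MeCN, 80 °C
Reagents that add atoms: benzyl bromide, BrCc1ccccc1
Why: Williamson etherification; the 2-hydroxyl is held in a hydrogen bond to the formyl oxygen and is flanked by CHO and CH3, so a weak base and one equivalent of halide should alkylate only the para hydroxyl, which becomes O7.

Step 2
Reactants: 2 4-(benzyloxy)-2-hydroxy-3-methylbenzaldehyde
Product: 3 4-(benzyloxy)-2-methoxy-3-methylbenzaldehyde
Conditions: MeI, K2CO3, DMF, 40 °C
Reagents that add atoms: iodomethane, CI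
Why: Williamson O-methylation of the remaining chelated phenol under more forcing conditions (carbonate in a dipolar solvent, excess MeI); this oxygen becomes the 5-methoxy group of the target.

Step 3
Reactants: 3 4-(benzyloxy)-2-methoxy-3-methylbenzaldehyde
Product: 5 4-(benzyloxy)-2-methoxy-3-methylphenol, via aryl formate 4 (not isolated)
Conditions: mCPBA, CH2Cl2, 0 °C to rt; then K2CO3 (cat.), MeOH, rt
Reagents that add atoms: 3-chloroperbenzoic acid, OOC(=O)c1cccc(Cl)c1
Why: Dakin-type Baeyer–Villiger oxidation; the aryl group, made electron-rich by the ortho and para oxygens, migrates in preference to hydride, and the resulting formate is methanolysed to the phenol whose oxygen sits on the future C4a.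

Step 4
Reactants: 5 4-(benzyloxy)-2-methoxy-3-methylphenol
Product: 6 4-(benzyloxy)-2-methoxy-3-methylphenyl N-(propan-2-yl)carbamate
Conditions: i-PrNCO, Et3N (cat.), CH2Cl2, rt
Reagents that add atoms: isopropyl isocyanate, CC(C)N=C=O
Why: Amine-catalysed addition of the phenol to the isocyanate (carbamoylation); it installs a strong directing group for ortho-metalation that can later be removed under mild base.

Step 5
Reactants: 6 4-(benzyloxy)-2-methoxy-3-methylphenyl N-(propan-2-yl)carbamate
Product: 10 4-(benzyloxy)-2-methoxy-3-methyl-6-(trimethylsilyl)phenyl N-(propan-2-yl)carbamate, via N-silyl carbamate 7 (not isolated), via aryllithium 8 (not isolated), via N-silyl C-silyl carbamate 9 (not isolated)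
Conditions: TBSOTf, TMEDA, Et2O, 0 °C to rt; n-BuLi, TMEDA, −78 °C; TMSCl, −78 °C to rt; aq NaHSO4
Reagents that add atoms: chlorotrimethylsilane, C[Si](C)(C)Cl
Why: Directed ortho-metalation of an aryl carbamate; the N–H is masked in the flask as the N-silyl derivative, and the carbamate then directs n-BuLi to its only free ortho position (the other carries OMe), so silicon can only be placed on the future C8a. The N-silyl group is lost on acidic work-up.

Step 6
Reactants: 10 4-(benzyloxy)-2-methoxy-3-methyl-6-(trimethylsilyl)phenyl N-(propan-2-yl)carbamate
Product: 12 4-(benzyloxy)-2-methoxy-3-methyl-6-(trimethylsilyl)phenyl trifluoromethanesulfonate, via silylphenol 11 (not isolated)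
Conditions: Et2NH, DBU, MeCN, 40 °C; then PhNTf2, 40 °C
Reagents that add atoms: N-phenylbis(trifluoromethanesulfonimide), O=S(=O)(N(c1ccccc1)S(=O)(=O)C(F)(F)F)C(F)(F)F
Why: Base-induced E1cB cleavage of the N-monosubstituted carbamate (the isocyanate is trapped by Et2NH as a urea) releases the phenoxide, which is O-triflated in the same flask; these mild, fluoride-free, non-acidic conditions leave the aryl–silicon bond and the benzyl ether untouched.

Step 7
Reactants: 13 4-hydroxy-3,5-dimethoxyphenylacetic acid
Product: 14 methyl 2-(4-hydroxy-3,5-dimethoxyphenyl)acetate
Conditions: MeOH, H2SO4 (cat.), reflux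
Reagents that add atoms: methanol, CO
Why: Fischer esterification driven by methanol as solvent; the phenol and the methyl ethers are inert.

Step 8
Reactants: 14 methyl 2-(4-hydroxy-3,5-dimethoxyphenyl)acetate
Product: 15 methyl 2-(4-benzyloxy-3,5-dimethoxyphenyl)acetate
Conditions: BnBr, K2CO3, DMF, 60 °C
Reagents that add atoms: benzyl bromide, BrCc1ccccc1
Why: Williamson etherification of the hindered phenol flanked by two methoxy groups; carbonate is too weak to deprotonate the benzylic ester position, so no C-benzylation is expected.

Step 9
Reactants: 15 methyl 2-(4-benzyloxy-3,5-dimethoxyphenyl)acetate; 16 methyl formate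
Product: 17 methyl (Z)-2-(4-benzyloxy-3,5-dimethoxyphenyl)-3-hydroxyprop-2-enoate
Conditions: NaH, THF, 0 °C to rt; then aq HCl
Reagents that add atoms: none
Why: Crossed Claisen condensation (C-formylation); only 15 can enolise, methyl formate is the more electrophilic ester, and the product is removed as its stabilised sodium enolate, which drives the equilibrium. Matching the formate to the methyl ester excludes transesterification.

Step 10
Reactants: 12 4-(benzyloxy)-2-methoxy-3-methyl-6-(trimethylsilyl)phenyl trifluoromethanesulfonate; 17 methyl (Z)-2-(4-benzyloxy-3,5-dimethoxyphenyl)-3-hydroxyprop-2-enoate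
Product: 19 7-(benzyloxy)-3-(4-benzyloxy-3,5-dimethoxyphenyl)-5-methoxy-6-methylchromen-4-one, via aryne 18 (not isolated)
Conditions: 12 (1.5 equiv), CsF (4 equiv), THF, 65 °C
Reagents that add atoms: none
Why: Proposed new method: fluoride attacks the silicon of 12 and triflate leaves from the neighbouring carbon, giving aryne 18; the enolate of 17 (formed by CsF) then adds through oxygen to C8a, the aryne terminus remote from the 5-methoxy group, because that group distorts the aryne toward attack at the distal carbon and inductively stabilises the carbanion developing at C4a beside it, and because C8a is flanked only by C8–H. The aryl anion at C4a attacks the ester carbonyl held cis to the enol oxygen in a 6-exo-trig closure and methoxide is expelled, so O1–C8a and C4–C4a form in one operation and ring C closes as the aromatic pyranone. The closest known reaction type is the fluoride-induced coupling of arynes with salicylate esters, which gives xanthones by the same O-arylation and intramolecular acyl substitution; here the phenoxide is replaced by an acyclic oxido-acrylate, for which this annulation has not been shown. Two selectivities are needed: regioselective addition to the unsymmetrical aryne, secured by the 3-alkoxy effect just described, and O- rather than C-arylation, favoured because the enolate carbon is fully substituted (aryl, ester, formyl) while the oxygen terminus is unhindered. Ring closure must outrun protonation of the aryl anion, which is helped by the cis geometry, by THF as solvent and by the absence of any added proton source; the enolate geometry equilibrates, so both enol isomers of 17 can feed the cyclisation. No stereocenter is formed. The excess of 12 allows for aryne consumed by the methoxide that is set free.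

Step 11
Reactants: 19 7-(benzyloxy)-3-(4-benzyloxy-3,5-dimethoxyphenyl)-5-methoxy-6-methylchromen-4-one
Product: 20 7-hydroxy-3-(4-hydroxy-3,5-dimethoxyphenyl)-5-methoxy-6-methylchromen-4-one
Conditions: H2 (1 atm), 10% Pd/C, EtOAc/MeOH, rt
Reagents that add atoms: none
Why: Catalytic hydrogenolysis of both aryl benzyl ethers; the methyl ethers are inert and the trisubstituted C2=C3 bond of the vinylogous ester is reduced much more slowly than benzylic C–O bonds are cleaved, so the reaction should be stopped at full debenzylation.

## Compound list

1 | 2,4-dihydroxy-3-methylbenzaldehyde | Cc1c(O)ccc(C=O)c1O | starting material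
2 | 4-(benzyloxy)-2-hydroxy-3-methylbenzaldehyde | Cc1c(OCc2ccccc2)ccc(C=O)c1O | intermediate
3 | 4-(benzyloxy)-2-methoxy-3-methylbenzaldehyde | COc1c(C=O)ccc(OCc2ccccc2)c1C | intermediate
4 | 4-(benzyloxy)-2-methoxy-3-methylphenyl formate | COc1c(OC=O)ccc(OCc2ccccc2)c1C | intermediate (not isolated)
5 | 4-(benzyloxy)-2-methoxy-3-methylphenol | COc1c(O)ccc(OCc2ccccc2)c1C | intermediate
6 | 4-(benzyloxy)-2-methoxy-3-methylphenyl N-(propan-2-yl)carbamate | COc1c(OC(=O)NC(C)C)ccc(OCc2ccccc2)c1C | intermediate
7 | 4-(benzyloxy)-2-methoxy-3-methylphenyl N-(tert-butyldimethylsilyl)-N-(propan-2-yl)carbamate | COc1c(OC(=O)N(C(C)C)[Si](C)(C)C(C)(C)C)ccc(OCc2ccccc2)c1C | intermediate (not isolated)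
8 | 6-lithio derivative of 7 (lithium on the ring carbon ortho to the carbamate) | COc1c(OC(=O)N(C(C)C)[Si](C)(C)C(C)(C)C)c([Li])cc(OCc2ccccc2)c1C | intermediate (not isolated)
9 | 4-(benzyloxy)-2-methoxy-3-methyl-6-(trimethylsilyl)phenyl N-(tert-butyldimethylsilyl)-N-(propan-2-yl)carbamate | COc1c(OC(=O)N(C(C)C)[Si](C)(C)C(C)(C)C)c([Si](C)(C)C)cc(OCc2ccccc2)c1C | intermediate (not isolated)
10 | 4-(benzyloxy)-2-methoxy-3-methyl-6-(trimethylsilyl)phenyl N-(propan-2-yl)carbamate | COc1c(OC(=O)NC(C)C)c([Si](C)(C)C)cc(OCc2ccccc2)c1C | intermediate
11 | 4-(benzyloxy)-2-methoxy-3-methyl-6-(trimethylsilyl)phenol (present as its phenoxide) | COc1c(O)c([Si](C)(C)C)cc(OCc2ccccc2)c1C | intermediate (not isolated)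
12 | 4-(benzyloxy)-2-methoxy-3-methyl-6-(trimethylsilyl)phenyl trifluoromethanesulfonate | COc1c(OS(=O)(=O)C(F)(F)F)c([Si](C)(C)C)cc(OCc2ccccc2)c1C | intermediate
13 | 4-hydroxy-3,5-dimethoxyphenylacetic acid | COc1cc(CC(=O)O)cc(OC)c1O | starting material
14 | methyl 2-(4-hydroxy-3,5-dimethoxyphenyl)acetate | COC(=O)Cc1cc(OC)c(O)c(OC)c1 | intermediate
15 | methyl 2-(4-benzyloxy-3,5-dimethoxyphenyl)acetate | COC(=O)Cc1cc(OC)c(OCc2ccccc2)c(OC)c1 | intermediate
16 | methyl formate | COC=O | starting material
17 | methyl (Z)-2-(4-benzyloxy-3,5-dimethoxyphenyl)-3-hydroxyprop-2-enoate | COC(=O)/C(=C\O)c1cc(OC)c(OCc2ccccc2)c(OC)c1 | intermediate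
18 | 5-(benzyloxy)-3-methoxy-4-methylbenzyne (1-(benzyloxy)-4,5-didehydro-3-methoxy-2-methylbenzene) | COC1=C(C)C(OCc2ccccc2)=CC#C1 | intermediate (not isolated)
19 | 7-(benzyloxy)-3-(4-benzyloxy-3,5-dimethoxyphenyl)-5-methoxy-6-methylchromen-4-one | COc1cc(-c2coc3cc(OCc4ccccc4)c(C)c(OC)c3c2=O)cc(OC)c1OCc1ccccc1 | intermediate
20 | 7-hydroxy-3-(4-hydroxy-3,5-dimethoxyphenyl)-5-methoxy-6-methylchromen-4-one | COc1cc(-c2coc3cc(O)c(C)c(OC)c3c2=O)cc(OC)c1O | target

## Step count and risk

Total step count: 11 (steps 1 to 6 for the ring A partner, steps 7 to 9 for the ring B partner, step 10 coupling, step 11 deprotection).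
Longest linear sequence: 8 steps (1, 2, 3, 4, 5, 6, 10, 11).

Least certain steps:

Step 10 (key step, proposed new method). The most likely failure is arylation of the enolate at carbon, which would lead to insertion of the aryne into the carbon–formyl bond. The second is protonation of the aryl anion before it reaches the ester, which would leave ring C open. Consumption of the aryne by the liberated methoxide would lower conversion further. The fallback uses known chemistry, sets out from 15 and 12 and returns at 19. 15 is saponified (LiOH, THF/H2O) to 2-(4-benzyloxy-3,5-dimethoxyphenyl)acetic acid F1. F1 and 12 are heated with CsF in THF in a sealed vessel (about 125 °C). The carboxylate oxygen adds to the same aryne 18 at C8a, the aryl anion attacks the carboxyl carbon, and the four-membered adduct opens. This is the known carbon–oxygen insertion of arynes into carboxylic acids, and it should give 1-[4-(benzyloxy)-6-hydroxy-2-methoxy-3-methylphenyl]-2-(4-benzyloxy-3,5-dimethoxyphenyl)ethan-1-one F2 with the same regiochemistry. Heating F2 with N,N-dimethylformamide dimethyl acetal in toluene gives (E)-1-[4-(benzyloxy)-6-hydroxy-2-methoxy-3-methylphenyl]-2-(4-benzyloxy-3,5-dimethoxyphenyl)-3-(dimethylamino)prop-2-en-1-one F3 (not isolated; its geometry is of no consequence). F3 closes with loss of dimethylamine to 19, which is the classical deoxybenzoin route to isoflavones.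

Step 5 (directed metalation and silylation). The most likely failure is loss of chemoselectivity in the lithiation: deprotonation of the ring methyl group or of the benzyl ether methylene, or migration of the carbamoyl group to carbon (anionic Fries rearrangement) if the aryllithium warms before it is silylated. The fallback sets out from 5 and returns at 12, bypassing steps 4 to 6. Amine-mediated ortho-bromination of 5 (NBS, catalytic i-Pr2NH, CH2Cl2, 0 °C) gives 4-(benzyloxy)-6-bromo-2-methoxy-3-methylphenol F4. O-Silylation with hexamethyldisilazane gives [4-(benzyloxy)-6-bromo-2-methoxy-3-methylphenoxy]trimethylsilane F5. Treating F5 with n-BuLi in THF at −78 °C causes bromine–lithium exchange and an oxygen-to-carbon silyl shift (retro-Brook rearrangement) to the lithium salt of 11, which is trapped with Tf2O to give 12. The weak point of this fallback is site selectivity in the bromination between the position ortho to the hydroxyl and the position ortho to the benzyloxy group, which is why it is not the first choice.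

Step 11 (hydrogenolysis). The most likely failure is over-reduction, meaning saturation of the C2=C3 bond once the benzyl groups are gone, or incomplete cleavage of the hindered ring B benzyl ether if the reaction is stopped early. The fallback sets out from 19 and returns at 20 and makes no new intermediate. It is an acidolytic debenzylation in CF3CO2H with pentamethylbenzene as benzyl-cation acceptor at room temperature, which involves no reduction and leaves all three methyl ethers, including the 5-methoxy group, in place.

Step 1 (selective monobenzylation). The most likely failure is over-alkylation to the bis-benzyl ether, or incomplete conversion leaving diol that would later be dimethylated. The fallback sets out from 1 and returns at 2. Exhaustive benzylation (excess BnBr, K2CO3, DMF) gives 2,4-bis(benzyloxy)-3-methylbenzaldehyde F6. The benzyl ether ortho to the formyl group is then removed selectively by chelation-controlled cleavage with MgBr2 etherate in toluene/Et2O, which leaves the para benzyl ether untouched and gives 2.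

## Further compounds

F1 | step 10 | 2-(4-benzyloxy-3,5-dimethoxyphenyl)acetic acid | COc1cc(CC(=O)O)cc(OC)c1OCc1ccccc1
F2 | step 10 | 1-[4-(benzyloxy)-6-hydroxy-2-methoxy-3-methylphenyl]-2-(4-benzyloxy-3,5-dimethoxyphenyl)ethan-1-one | COc1cc(CC(=O)c2c(O)cc(OCc3ccccc3)c(C)c2OC)cc(OC)c1OCc1ccccc1
F3 | step 10 | (E)-1-[4-(benzyloxy)-6-hydroxy-2-methoxy-3-methylphenyl]-2-(4-benzyloxy-3,5-dimethoxyphenyl)-3-(dimethylamino)prop-2-en-1-one | CN(C)/C=C(/C(=O)c1c(O)cc(OCc2ccccc2)c(C)c1OC)c1cc(OC)c(OCc2ccccc2)c(OC)c1
F4 | step 5 | 4-(benzyloxy)-6-bromo-2-methoxy-3-methylphenol | COc1c(O)c(Br)cc(OCc2ccccc2)c1C
F5 | step 5 | [4-(benzyloxy)-6-bromo-2-methoxy-3-methylphenoxy]trimethylsilane | COc1c(O[Si](C)(C)C)c(Br)cc(OCc2ccccc2)c1C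
F0 | step 11 | none | none
F6 | step 1 | 2,4-bis(benzyloxy)-3-methylbenzaldehyde | Cc1c(OCc2ccccc2)ccc(C=O)c1OCc1ccccc1
A1 | alternative 1 | [4-iodo-3-methoxy-5-(methoxymethoxy)-2-methylphenoxy]tri(propan-2-yl)silane | COCOc1cc(O[Si](C(C)C)(C(C)C)C(C)C)c(C)c(OC)c1I
A2 | alternative 1 | 2-[1-(4-benzyloxy-3,5-dimethoxyphenyl)ethenyl]-4,4,5,5-tetramethyl-1,3,2-dioxaborolane | C=C(B1OC(C)(C)C(C)(C)O1)c1cc(OC)c(OCc2ccccc2)c(OC)c1
A3 | alternative 1 | 2-(4-benzyloxy-3,5-dimethoxyphenyl)-1-[2-methoxy-6-(methoxymethoxy)-3-methyl-4-(triisopropylsilyloxy)phenyl]prop-2-en-1-one | COCOc1cc(O[Si](C(C)C)(C(C)C)C(C)C)c(C)c(OC)c1C(=O)C(=C)c1cc(OC)c(OCc2ccccc2)c(OC)c1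
A4 | alternative 2 | 5-(4-benzyloxy-3,5-dimethoxyphenyl)-2-(2-diazoacetyl)pyran-4-one | [N-]=[N+]=CC(=O)c1cc(=O)c(-c2cc(OC)c(OCc3ccccc3)c(OC)c2)co1
A5 | alternative 2 | triisopropyl(prop-1-yn-1-yloxy)silane | CC#CO[Si](C(C)C)(C(C)C)C(C)C
A6 | alternative 2 | 3-(4-benzyloxy-3,5-dimethoxyphenyl)-5-hydroxy-6-methyl-7-(triisopropylsilyloxy)chromen-4-one | COc1cc(-c2coc3cc(O[Si](C(C)C)(C(C)C)C(C)C)c(C)c(O)c3c2=O)cc(OC)c1OCc1ccccc1
A7 | alternative 3 | (Z)-2-(4-benzyloxy-3,5-dimethoxyphenyl)-3-[4-methyl-3,5-di(propan-2-yloxy)phenoxy]prop-2-enoic acid | OC(=O)/C(=C\Oc1cc(OC(C)C)c(C)c(OC(C)C)c1)c1cc(OC)c(OCc2ccccc2)c(OC)c1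
A8 | alternative 3 | 3-(4-benzyloxy-3,5-dimethoxyphenyl)-6-methyl-5,7-di(propan-2-yloxy)chromen-4-one | COc1cc(-c2coc3cc(OC(C)C)c(C)c(OC(C)C)c3c2=O)cc(OC)c1OCc1ccccc1
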